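## Retrosynthetic overview

1. The angelate is installed last on tetraol 30 (primary hydroxyls silylated). Tetraol 30 comes from decalin 29 by one acid treatment that turns the allylsilane C17–C8=C9 into C8=C17 plus C9–H and opens both acetonides.
2. Decalin 29 comes from the acyclic nitrotriene 27 by one intramolecular Diels–Alder reaction that forms C5–C10 (ring A) and C6–C7 (ring B) and sets C5 and C10. The nitro group on C6 is a traceless activator.
3. Enabling feature: ring B (C5–C6–C7–C8–C9–C10) is a cyclohexane with an exocyclic C8=C17 alkene next to C9–H, sharing the C5–C10 bond with ring A. That is the retron of a C7=C8–C9=C10 diene carrying CH2SiMe3 on C8 and a C5=C6 dienophile tethered through C1–C4. The 1,3-related O3 and O18 allow a temporary 1,3-dioxane that rigidifies this tether.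
4. Triene 27 comes from Negishi union of alkylzinc 20 (C1–C5, C18, C19; stereodiad from an iridium-catalysed tert-(hydroxy)prenylation) with enol triflate 19 (C8–C16, C20), then ester to allylsilane and CH2OH to nitroalkene.
5. Ring order: temporary dioxane (step 4) and dioxepine (step 8) first; rings A and B together (step 18); temporary rings opened (step 20).

Key step: step 18

Assumption: the (S)-Tol-BINAP-modified iridium catalyst is taken to deliver the (2R,3R)-diol 4; if the sense of induction is the opposite, the (R)-ligand is used and nothing else changes.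

Numbering: locants C1–C20 are the labdane locants of the target. Ring A = C1–C5 and C10; ring B = C5–C10; C17 = methylene carbon on C8; C18 = hydroxymethyl and C19 = methyl on C4; C20 = methyl on C10; C11–C16 = side chain.

## Route

Step 1
Reactants: 1 3-(benzyloxy)propan-1-ol; 2 2-methyl-2-vinyloxirane (isoprene monoxide, racemic)
Product: 4 (2R,3R)-5-(benzyloxy)-2-ethenyl-2-methylpentane-1,3-diol, via 3-(benzyloxy)propanal 3 (not isolated)
Conditions: π-allyliridium C,O-benzoate preformed from [Ir(cod)Cl]2, (S)-Tol-BINAP, 4-cyano-3-nitrobenzoic acid and allyl acetate (5 mol %), K3PO4 (5 mol %), THF, 60 °C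
Reagents that add atoms: none
Why: Iridium-catalysed redox-triggered tert-(hydroxy)prenylation: dehydrogenation of 1 gives aldehyde 3 and an iridium hydride that opens 2 (its stereocentre is erased) to an (E)-σ-allyliridium species, which adds through a closed chair transition state, so that the ligand sets the carbinol centre C3 as R and the (E)-allyl geometry puts the hydroxymethyl group anti to the new hydroxyl and sets quaternary C4 as R (the hydroxymethyl arm is the future C5, the vinyl group the future C18).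

Step 2
Reactants: 4 diol from step 1
Product: 5 (3R,4R)-1-(benzyloxy)-4-{[(tert-butyldimethylsilyl)oxy]methyl}-4-methylhex-5-en-3-ol
Conditions: TBSCl (1.05 equiv), imidazole, CH2Cl2, 0 °C
Reagents that add atoms: tert-butyldimethylsilyl chloride, CC(C)(C)[Si](C)(C)Cl
Why: Silylation of the primary hydroxyl should be much faster than that of the secondary carbinol flanked by the quaternary centre, which marks the arm that becomes C5.

Step 3
Reactants: 5 silyl ether from step 2
Product: 7 (2R,3R)-5-(benzyloxy)-2-{[(tert-butyldimethylsilyl)oxy]methyl}-2-methylpentane-1,3-diol, via hydroxy aldehyde 6 (not isolated)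
Conditions: O3, CH2Cl2–MeOH, −78 °C; then NaBH4, −78 → 0 °C
Reagents that add atoms: ozone, [O-][O+]=O
Why: Ozonolysis of the only alkene and in situ borohydride reduction of aldehyde 6 turn the vinyl group into the C18 hydroxymethyl group; the quaternary centre has no α-hydrogen, and reduction at low temperature should outrun retro-aldol cleavage and silyl migration.

Step 4
Reactants: 7 diol from step 3
Product: 8 (4R,5R)-4-[2-(benzyloxy)ethyl]-5-{[(tert-butyldimethylsilyl)oxy]methyl}-2,2,5-trimethyl-1,3-dioxane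
Conditions: 2,2-dimethoxypropane, PPTS (cat.), CH2Cl2, rt
Reagents that add atoms: 2,2-dimethoxypropane, COC(C)(C)OC
Why: Acid-catalysed acetal exchange closes the six-membered 1,3-dioxane on O3 and O18 (the only 1,3-diol), giving the template in which the C2 chain and the C5 arm are both equatorial and the C19 methyl is axial.

Step 5
Reactants: 8 benzyl ether from step 4
Product: 9 2-[(4R,5R)-5-{[(tert-butyldimethylsilyl)oxy]methyl}-2,2,5-trimethyl-1,3-dioxan-4-yl]ethan-1-ol
Conditions: H2 (1 atm), Pd/C, EtOAc, rt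
Reagents that add atoms: none
Why: Hydrogenolysis of the benzyl ether over Pd/C in a neutral aprotic solvent leaves the silyl ether and the acetonide intact, and no alkene is present at this stage.

Step 6
Reactants: 9 alcohol from step 5
Product: 10 tert-butyl{[(4R,5R)-4-(2-iodoethyl)-2,2,5-trimethyl-1,3-dioxan-5-yl]methoxy}dimethylsilane
Conditions: I2, PPh3, imidazole, CH2Cl2, 0 °C → rt
Reagents that add atoms: iodine, II
Why: Appel-type iodination (Garegg–Samuelsson conditions) of the unhindered primary alcohol by SN2 displacement of the alkoxyphosphonium ion.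

Step 7
Reactants: 11 but-2-yne-1,4-diol
Product: 12 (2E)-2-(tributylstannyl)but-2-ene-1,4-diol
Conditions: Bu3SnH, PdCl2(PPh3)2 (2 mol %), THF, rt
Reagents that add atoms: tributyltin hydride, CCCC[SnH](CCCC)CCCC
Why: Palladium-catalysed syn-hydrostannation of the symmetrical alkyne (no regiochemical issue) places Sn and H cis, so the two hydroxymethyl groups are cis, which is the geometry of the C13=C14 bond of the target.

Step 8
Reactants: 12 stannyl diol from step 7
Product: 13 tributyl(2,2-dimethyl-4,7-dihydro-1,3-dioxepin-5-yl)stannane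
Conditions: 2,2-dimethoxypropane, PPTS (cat.), CH2Cl2, rt
Reagents that add atoms: 2,2-dimethoxypropane, COC(C)(C)OC
Why: The cis-1,4-diol closes a seven-membered isopropylidene acetal by acetal exchange, which masks O15 and O16 through all later basic and organometallic steps.

Step 9
Reactants: 13 stannane from step 8
Product: 15 2-(2,2-dimethyl-4,7-dihydro-1,3-dioxepin-5-yl)ethan-1-ol, via alkenyllithium 14 (not isolated)
Conditions: n-BuLi, THF, −78 °C; then ethylene oxide, BF3·OEt2, −78 °C
Reagents that add atoms: ethylene oxide, C1CO1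
Why: Tin–lithium exchange gives the ring alkenyllithium 14, which opens ethylene oxide under BF3 activation at low temperature, before β-alkoxide elimination can occur, and so adds C12 and C11.

Step 10
Reactants: 15 alcohol from step 9
Product: 16 5-(2-iodoethyl)-2,2-dimethyl-4,7-dihydro-1,3-dioxepine
Conditions: I2, PPh3, imidazole, CH2Cl2, 0 °C
Reagents that add atoms: iodine, II
Why: Appel-type iodination of the primary homoallylic alcohol under neutral conditions that the acetal tolerates.

Step 11
Reactants: 16 iodide from step 10; 17 ethyl acetoacetate (2 equiv)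
Product: 18 ethyl 2-acetyl-4-(2,2-dimethyl-4,7-dihydro-1,3-dioxepin-5-yl)butanoate (racemic)
Conditions: K2CO3, DMF, rt → 50 °C
Reagents that add atoms: none
Why: C-Alkylation (SN2) of the β-keto ester enolate, which is soft and weakly basic and so should favour substitution over E2 of the homoallylic iodide; excess 17 limits dialkylation, and the new centre is racemic and becomes sp2 in step 12.

Step 12
Reactants: 18 β-keto ester from step 11
Product: 19 ethyl (2E)-2-[2-(2,2-dimethyl-4,7-dihydro-1,3-dioxepin-5-yl)ethyl]-3-{[(trifluoromethyl)sulfonyl]oxy}but-2-enoate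
Conditions: Tf2O, aq. Me4NOH, hexanes–CH2Cl2, 0–5 °C
Reagents that add atoms: trifluoromethanesulfonic anhydride, O=S(=O)(OS(=O)(=O)C(F)(F)F)C(F)(F)F
Why: O-Triflation of the non-chelated tetramethylammonium enolate under biphasic conditions should give the (E)-enol triflate (triflate trans to the ester), the geometry that later puts C1 outside and the C20 methyl inside the diene.

Step 13
Reactants: 10 iodide from step 6; 19 enol triflate from step 12
Product: 21 ethyl (2E)-5-[(4R,5R)-5-{[(tert-butyldimethylsilyl)oxy]methyl}-2,2,5-trimethyl-1,3-dioxan-4-yl]-2-[2-(2,2-dimethyl-4,7-dihydro-1,3-dioxepin-5-yl)ethyl]-3-methylpent-2-enoate, via alkylzinc iodide 20 (not isolated)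
Conditions: Zn dust, LiCl, THF, 40 °C; then 19, Pd(OAc)2 (2 mol %), SPhos (4 mol %), THF, rt
Reagents that add atoms: none
Why: Zinc insertion into the primary iodide (the oxygen is γ, so there is no β-leaving group) gives alkylzinc 20, which undergoes stereoretentive palladium-catalysed Negishi cross-coupling with the enol triflate to give the tetrasubstituted (E)-enoate.

Step 14
Reactants: 21 silyl ether from step 13
Product: 22 ethyl (2E)-2-[2-(2,2-dimethyl-4,7-dihydro-1,3-dioxepin-5-yl)ethyl]-5-[(4R,5S)-5-(hydroxymethyl)-2,2,5-trimethyl-1,3-dioxan-4-yl]-3-methylpent-2-enoate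
Conditions: TBAF, THF, 0 °C → rt
Reagents that add atoms: none
Why: Fluoride cleaves the only silyl ether while both acetals and the hindered enoate are inert, and removing silicon here avoids exposing the later allylsilane to fluoride.

Step 15
Reactants: 22 hydroxy ester from step 14
Product: 24 {(4R,5S)-4-[(3E)-4-[2-(2,2-dimethyl-4,7-dihydro-1,3-dioxepin-5-yl)ethyl]-3-methyl-5-[(trimethylsilyl)methyl]hexa-3,5-dien-1-yl]-2,2,5-trimethyl-1,3-dioxan-5-yl}methanol, via bis(silylmethyl) carbinol 23 (not isolated)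
Conditions: Me3SiCH2MgCl (5 equiv), CeCl3 (5 equiv), THF, −78 °C → rt; then silica gel, CH2Cl2, rt
Reagents that add atoms: (trimethylsilyl)methylmagnesium chloride, C[Si](C)(C)C[Mg]Cl
Why: Cerium-mediated double 1,2-addition to the ester (the free hydroxyl consumes one equivalent) gives carbinol 23, whose Peterson elimination on silica gel delivers the 2-(silylmethyl)-1,3-diene (Bunnelle allylsilane synthesis) without touching the C9=C10 geometry.

Step 16
Reactants: 24 diene alcohol from step 15
Product: 25 (4R,5S)-4-[(3E)-4-[2-(2,2-dimethyl-4,7-dihydro-1,3-dioxepin-5-yl)ethyl]-3-methyl-5-[(trimethylsilyl)methyl]hexa-3,5-dien-1-yl]-2,2,5-trimethyl-1,3-dioxane-5-carbaldehyde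
Conditions: Dess–Martin periodinane, NaHCO3, CH2Cl2, 0 °C → rt
Reagents that add atoms: none
Why: Dess–Martin oxidation of the neopentyl primary alcohol under buffered conditions that the allylsilane and the acetals tolerate; the aldehyde has no α-hydrogen and cannot epimerise.

Step 17
Reactants: 25 aldehyde from step 16
Product: 27 (4R,5S)-4-[(3E)-4-[2-(2,2-dimethyl-4,7-dihydro-1,3-dioxepin-5-yl)ethyl]-3-methyl-5-[(trimethylsilyl)methyl]hexa-3,5-dien-1-yl]-2,2,5-trimethyl-5-[(E)-2-nitroethenyl]-1,3-dioxane, via nitro alcohol 26 (not isolated)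
Conditions: MeNO2, KOt-Bu (0.2 equiv), THF–t-BuOH, 0 °C; then MsCl, i-Pr2NEt, CH2Cl2, −20 → 0 °C
Reagents that add atoms: nitromethane, C[N+](=O)[O-]
Why: Henry addition of nitromethane to the non-enolisable aldehyde gives nitro alcohol 26, and mesylation followed by E1cB elimination gives the (E)-nitroalkene, which brings in C6 together with its activating group.

Step 18
Reactants: 27 nitrotriene from step 17
Product: 28 (3R,4S,5S,6R,10R)-3,18:15,16-bis-O-isopropylidene-6-nitro-17-(trimethylsilyl)labda-8,13-diene-3,15,16,18-tetrol (trans-fused rings A/B, C8=C9 in ring B)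
Conditions: toluene (0.01 M), BHT (cat.), 110 °C, sealed tube
Reagents that add atoms: none
Why: Thermal type 1 intramolecular Diels–Alder reaction in which the C7=C8–C9=C10 diene, made electron-rich by the allylic C–Si bond and its alkyl groups, adds suprafacially to the nitro-activated C5=C6 dienophile in a concerted, asynchronous [4+2] cycloaddition. The closest known reactions are the thermal cyclisation of (E)-1-nitro-1,7,9-decatrienes to trans-fused nitrodecalins and Diels–Alder reactions of 1-vinyl-2,6,6-trimethylcyclohexene-type dienes, whose fully substituted terminus becomes the angular-methyl carbon. Ring A (C1–C5, C10) is closed by the C5–C10 bond with the four-atom tether C1–C4 joining diene and dienophile, and ring B (C5–C10) is the new cyclohexene, closed by the C6–C7 bond. C10 (quaternary) and C5 follow from the diene geometry (C1 outside, C20 methyl inside) combined with the nitro-endo, tether-anti transition state, which puts H5 trans to the C20 methyl; their absolute sense is dictated by the dioxane, whose equatorial C3–C2 and C4–C5 bonds can only be bridged through a chair with the C19 methyl axial; C6 (nitro trans to C4, from the E-nitroalkene) is erased in step 19. The step needs trans over cis ring fusion, which should be secured by the endo preference of the nitro group and by the fact that either cis-fused alternative must place C9 or C6 axial on the templated chair; regiochemistry is fixed by the tether, and the unactivated C13=C14 alkene cannot compete with the nitroalkene. The tetrasubstituted allylsilane C17–C8=C9 formed in the adduct is the latent C8=C17 methylene and C9–H of the target.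

Step 19
Reactants: 28 nitro decalin from step 18
Product: 29 (3R,4S,5S,10R)-3,18:15,16-bis-O-isopropylidene-17-(trimethylsilyl)labda-8,13-diene-3,15,16,18-tetrol
Conditions: Bu3SnH (5 equiv), AIBN (0.5 equiv), toluene, 110 °C
Reagents that add atoms: none
Why: Radical denitration (tributyltin hydride chain): stannyl radical addition to the nitro group and C–N β-scission give the secondary C6 radical, which abstracts hydrogen from the stannane, the high stannane concentration outrunning 3-exo attack on the homoallylic alkene.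

Step 20
Reactants: 29 allylsilane bis-acetonide from step 19
Product: 30 (3R,4S,5S,9R,10S,13Z)-labda-8(17),13-diene-3,15,16,18-tetrol
Conditions: p-TsOH·H2O (0.3 equiv), CH2Cl2–MeOH (1:1), 0 °C → rt
Reagents that add atoms: none
Why: SE2′ protodesilylation: acid protonates the tetrasubstituted allylsilane at C9 from the face opposite the axial C20 methyl (axial attack, β-silyl cation at C8), which sets C9 as R with the side chain equatorial and generates the exocyclic C8=C17 alkene, while the same acid removes both isopropylidene acetals by methanolysis and the far less basic product alkene should not isomerise.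

Step 21
Reactants: 30 tetraol from step 20
Product: 31 (3R,4S,5S,9R,10S,13Z)-15,16,18-tris[(tert-butyldimethylsilyl)oxy]labda-8(17),13-dien-3-ol
Conditions: TBSCl (3.3 equiv), imidazole, DMF, 0 °C
Reagents that add atoms: tert-butyldimethylsilyl chloride, CC(C)(C)[Si](C)(C)Cl
Why: Selective silylation separates the three primary hydroxyls (O15, O16, O18) from the hindered secondary O3–H next to the quaternary carbon.

Step 22
Reactants: 31 tris-silyl ether from step 21; 32 angelic acid [(2Z)-2-methylbut-2-enoic acid]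
Product: 34 (3R,4S,5S,9R,10S,13Z)-15,16,18-tris[(tert-butyldimethylsilyl)oxy]labda-8(17),13-dien-3-yl (2Z)-2-methylbut-2-enoate, via mixed anhydride 33 (not isolated)
Conditions: 32, 2,4,6-trichlorobenzoyl chloride, Et3N, toluene, rt; then 31, 80 °C (no DMAP)
Reagents that add atoms: none
Why: Yamaguchi-type acylation through mixed anhydride 33 in hot toluene without a nucleophilic catalyst, conditions under which angelates are formed without Z to E isomerisation to the tiglate.

Step 23
Reactants: 34 silylated angelate from step 22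
Product: 35 (3R,4S,5S,9R,10S,13Z)-15,16,18-trihydroxylabda-8(17),13-dien-3-yl (2Z)-2-methylbut-2-enoate (CNP0237954.1)
Conditions: HF·pyridine, pyridine, THF, 0 °C → rt
Reagents that add atoms: none
Why: Buffered HF·pyridine removes the three primary silyl ethers under mildly acidic conditions that avoid base-induced acyl migration from O3 to O18 and leave the angelate and both alkenes untouched.

## Compound list

1 | 3-(benzyloxy)propan-1-ol | OCCCOCc1ccccc1 | starting material
2 | 2-methyl-2-vinyloxirane (isoprene monoxide, racemic) | C=CC1(C)CO1 | starting material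
3 | 3-(benzyloxy)propanal | O=CCCOCc1ccccc1 | intermediate (not isolated)
4 | (2R,3R)-5-(benzyloxy)-2-ethenyl-2-methylpentane-1,3-diol | OC[C@@](C)(C=C)[C@H](O)CCOCc1ccccc1 | intermediate
5 | (3R,4R)-1-(benzyloxy)-4-{[(tert-butyldimethylsilyl)oxy]methyl}-4-methylhex-5-en-3-ol | CC(C)(C)[Si](C)(C)OC[C@@](C)(C=C)[C@H](O)CCOCc1ccccc1 | intermediate
6 | (2R,3R)-5-(benzyloxy)-2-{[(tert-butyldimethylsilyl)oxy]methyl}-3-hydroxy-2-methylpentanal | CC(C)(C)[Si](C)(C)OC[C@@](C)(C=O)[C@H](O)CCOCc1ccccc1 | intermediate (not isolated)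
7 | (2R,3R)-5-(benzyloxy)-2-{[(tert-butyldimethylsilyl)oxy]methyl}-2-methylpentane-1,3-diol | CC(C)(C)[Si](C)(C)OC[C@@](C)(CO)[C@H](O)CCOCc1ccccc1 | intermediate
8 | (4R,5R)-4-[2-(benzyloxy)ethyl]-5-{[(tert-butyldimethylsilyl)oxy]methyl}-2,2,5-trimethyl-1,3-dioxane | CC(C)(C)[Si](C)(C)OC[C@@]1(C)COC(C)(C)O[C@@H]1CCOCc1ccccc1 | intermediate
9 | 2-[(4R,5R)-5-{[(tert-butyldimethylsilyl)oxy]methyl}-2,2,5-trimethyl-1,3-dioxan-4-yl]ethan-1-ol | CC(C)(C)[Si](C)(C)OC[C@@]1(C)COC(C)(C)O[C@@H]1CCO | intermediate
10 | tert-butyl{[(4R,5R)-4-(2-iodoethyl)-2,2,5-trimethyl-1,3-dioxan-5-yl]methoxy}dimethylsilane | CC(C)(C)[Si](C)(C)OC[C@@]1(C)COC(C)(C)O[C@@H]1CCI | intermediate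
11 | but-2-yne-1,4-diol | OCC#CCO | starting material
12 | (2E)-2-(tributylstannyl)but-2-ene-1,4-diol | OC/C=C(\CO)[Sn](CCCC)(CCCC)CCCC | intermediate
13 | tributyl(2,2-dimethyl-4,7-dihydro-1,3-dioxepin-5-yl)stannane | CCCC[Sn](CCCC)(CCCC)C1=CCOC(C)(C)OC1 | intermediate
14 | (2,2-dimethyl-4,7-dihydro-1,3-dioxepin-5-yl)lithium | [Li]C1=CCOC(C)(C)OC1 | intermediate (not isolated)
15 | 2-(2,2-dimethyl-4,7-dihydro-1,3-dioxepin-5-yl)ethan-1-ol | OCCC1=CCOC(C)(C)OC1 | intermediate
16 | 5-(2-iodoethyl)-2,2-dimethyl-4,7-dihydro-1,3-dioxepine | ICCC1=CCOC(C)(C)OC1 | intermediate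
17 | ethyl acetoacetate (ethyl 3-oxobutanoate) | CCOC(=O)CC(C)=O | starting material
18 | ethyl 2-acetyl-4-(2,2-dimethyl-4,7-dihydro-1,3-dioxepin-5-yl)butanoate (racemic) | CCOC(=O)C(CCC1=CCOC(C)(C)OC1)C(C)=O | intermediate
19 | ethyl (2E)-2-[2-(2,2-dimethyl-4,7-dihydro-1,3-dioxepin-5-yl)ethyl]-3-{[(trifluoromethyl)sulfonyl]oxy}but-2-enoate | CCOC(=O)/C(CCC1=CCOC(C)(C)OC1)=C(/OS(=O)(=O)C(F)(F)F)C | intermediate
20 | {2-[(4R,5R)-5-{[(tert-butyldimethylsilyl)oxy]methyl}-2,2,5-trimethyl-1,3-dioxan-4-yl]ethyl}zinc iodide | CC(C)(C)[Si](C)(C)OC[C@@]1(C)COC(C)(C)O[C@@H]1CC[Zn]I | intermediate (not isolated)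
21 | ethyl (2E)-5-[(4R,5R)-5-{[(tert-butyldimethylsilyl)oxy]methyl}-2,2,5-trimethyl-1,3-dioxan-4-yl]-2-[2-(2,2-dimethyl-4,7-dihydro-1,3-dioxepin-5-yl)ethyl]-3-methylpent-2-enoate | CCOC(=O)/C(CCC1=CCOC(C)(C)OC1)=C(/CC[C@H]2OC(C)(C)OC[C@]2(C)CO[Si](C)(C)C(C)(C)C)C | intermediate
22 | ethyl (2E)-2-[2-(2,2-dimethyl-4,7-dihydro-1,3-dioxepin-5-yl)ethyl]-5-[(4R,5S)-5-(hydroxymethyl)-2,2,5-trimethyl-1,3-dioxan-4-yl]-3-methylpent-2-enoate | CCOC(=O)/C(CCC1=CCOC(C)(C)OC1)=C(/CC[C@H]2OC(C)(C)OC[C@]2(C)CO)C | intermediate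
23 | (3E)-3-[2-(2,2-dimethyl-4,7-dihydro-1,3-dioxepin-5-yl)ethyl]-6-[(4R,5S)-5-(hydroxymethyl)-2,2,5-trimethyl-1,3-dioxan-4-yl]-4-methyl-1-(trimethylsilyl)-2-[(trimethylsilyl)methyl]hex-3-en-2-ol | C[Si](C)(C)CC(O)(C[Si](C)(C)C)/C(CCC1=CCOC(C)(C)OC1)=C(/CC[C@H]2OC(C)(C)OC[C@]2(C)CO)C | intermediate (not isolated)
24 | {(4R,5S)-4-[(3E)-4-[2-(2,2-dimethyl-4,7-dihydro-1,3-dioxepin-5-yl)ethyl]-3-methyl-5-[(trimethylsilyl)methyl]hexa-3,5-dien-1-yl]-2,2,5-trimethyl-1,3-dioxan-5-yl}methanol | C=C(C[Si](C)(C)C)/C(CCC1=CCOC(C)(C)OC1)=C(/CC[C@H]2OC(C)(C)OC[C@]2(C)CO)C | intermediate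
25 | (4R,5S)-4-[(3E)-4-[2-(2,2-dimethyl-4,7-dihydro-1,3-dioxepin-5-yl)ethyl]-3-methyl-5-[(trimethylsilyl)methyl]hexa-3,5-dien-1-yl]-2,2,5-trimethyl-1,3-dioxane-5-carbaldehyde | C=C(C[Si](C)(C)C)/C(CCC1=CCOC(C)(C)OC1)=C(/CC[C@H]2OC(C)(C)OC[C@]2(C)C=O)C | intermediate
26 | nitroaldol adduct of 25: 2-nitro-1-hydroxyethyl group in place of the formyl group (both carbinol epimers) | C=C(C[Si](C)(C)C)/C(CCC1=CCOC(C)(C)OC1)=C(/CC[C@H]2OC(C)(C)OC[C@]2(C)C(O)C[N+](=O)[O-])C | intermediate (not isolated)
27 | (4R,5S)-4-[(3E)-4-[2-(2,2-dimethyl-4,7-dihydro-1,3-dioxepin-5-yl)ethyl]-3-methyl-5-[(trimethylsilyl)methyl]hexa-3,5-dien-1-yl]-2,2,5-trimethyl-5-[(E)-2-nitroethenyl]-1,3-dioxane | C=C(C[Si](C)(C)C)/C(CCC1=CCOC(C)(C)OC1)=C(/CC[C@H]2OC(C)(C)OC[C@]2(C)/C=C/[N+](=O)[O-])C | intermediate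
28 | (3R,4S,5S,6R,10R)-3,18:15,16-bis-O-isopropylidene-6-nitro-17-(trimethylsilyl)labda-8,13-diene-3,15,16,18-tetrol | C[Si](C)(C)CC1=C(CCC3=CCOC(C)(C)OC3)[C@]2(C)CC[C@H]4OC(C)(C)OC[C@]4(C)[C@H]2[C@H]([N+](=O)[O-])C1 | intermediate
29 | (3R,4S,5S,10R)-3,18:15,16-bis-O-isopropylidene-17-(trimethylsilyl)labda-8,13-diene-3,15,16,18-tetrol | C[Si](C)(C)CC1=C(CCC3=CCOC(C)(C)OC3)[C@]2(C)CC[C@H]4OC(C)(C)OC[C@]4(C)[C@H]2CC1 | intermediate
30 | (3R,4S,5S,9R,10S,13Z)-labda-8(17),13-diene-3,15,16,18-tetrol | C=C1CC[C@H]2[C@@](C)(CC[C@@H](O)[C@]2(C)CO)[C@@H]1CC/C(=C/CO)CO | intermediate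
31 | (3R,4S,5S,9R,10S,13Z)-15,16,18-tris[(tert-butyldimethylsilyl)oxy]labda-8(17),13-dien-3-ol | C=C1CC[C@H]2[C@@](C)(CC[C@@H](O)[C@]2(C)CO[Si](C)(C)C(C)(C)C)[C@@H]1CC/C(=C/CO[Si](C)(C)C(C)(C)C)CO[Si](C)(C)C(C)(C)C | intermediate
32 | angelic acid, (2Z)-2-methylbut-2-enoic acid | C/C=C(/C)C(=O)O | starting material
33 | (2Z)-2-methylbut-2-enoic 2,4,6-trichlorobenzoic anhydride | C/C=C(/C)C(=O)OC(=O)c1c(Cl)cc(Cl)cc1Cl | intermediate (not isolated)
34 | (3R,4S,5S,9R,10S,13Z)-15,16,18-tris[(tert-butyldimethylsilyl)oxy]labda-8(17),13-dien-3-yl (2Z)-2-methylbut-2-enoate | C=C1CC[C@H]2[C@@](C)(CC[C@@H](OC(=O)/C(C)=C\C)[C@]2(C)CO[Si](C)(C)C(C)(C)C)[C@@H]1CC/C(=C/CO[Si](C)(C)C(C)(C)C)CO[Si](C)(C)C(C)(C)C | intermediate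
35 | (3R,4S,5S,9R,10S,13Z)-15,16,18-trihydroxylabda-8(17),13-dien-3-yl (2Z)-2-methylbut-2-enoate (CNP0237954.1) | C=C1CC[C@H]2[C@@](C)(CC[C@@H](OC(=O)/C(C)=C\C)[C@]2(C)CO)[C@@H]1CC/C(=C/CO)CO | target

## Step count and risk

Total steps: 23.
Longest linear sequence: 17 steps (steps 1–6 then 13–23; the branch 7–12 then 13–23 is equally long).

Steps most likely to fail:

1. Step 18 (cycloaddition). The tetrasubstituted diene must reach an s-cis conformation with the C20 methyl inside, so ring closure may be slower than [1,5]-hydrogen shift in the diene or oligomerisation of the nitroalkene, and the preference for trans over cis fusion may erode at the temperature needed. Fallback (Lewis-acid-catalysed cycloaddition of an enal, then decarbonylation; it sets out from 25 and comes back at 29): Wittig reaction of aldehyde 25 with Ph3P=CHCHO (toluene, 80 °C) would give the (E)-enal triene F1. Me2AlCl (1.1 equiv, CH2Cl2, −78 → −20 °C) would activate the enal so that the intramolecular Diels–Alder reaction runs far below the temperature of the hydrogen shift, with a stronger endo preference on the same dioxane template, to give the 6-formyl decalin F2. Stoichiometric RhCl(PPh3)3 (toluene, 110 °C, Tsuji–Wilkinson decarbonylation) would then replace the formyl group by hydrogen and give 29, so that step 19 is not needed.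

2. Step 15 (allylsilane formation). The second addition to the hindered, conjugated ester may stall at the ketone stage, or the intermediate ketone may enolise and lose silicon. Fallback (stepwise acylation and methylenation; from 22 back to 24): AlMe3 with MeNH(OMe)·HCl (CH2Cl2, 0 °C → rt) would convert ester 22 into the Weinreb amide F3. Me3SiCH2MgCl (THF, 0 °C) would add once, the chelated tetrahedral intermediate preventing over-addition, to give the β-silyl ketone F4. Wittig methylenation with Ph3P=CH2 (THF, −78 → 0 °C) would then give diene 24.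

3. Step 19 (denitration). C–N homolysis of an unactivated secondary nitro group may be sluggish, with competing reduction at nitrogen to oxime or hydroxylamine. Fallback (polar removal of nitrogen through the ketone; from 28 back to 29): the nitronate of 28 (KOt-Bu, THF, 0 °C) would be treated with buffered aqueous TiCl3 (NH4OAc, pH 5, McMurry variant of the Nef reaction) to give the C6 ketone F5. TsNHNH2 (EtOH, rt) would give the tosylhydrazone F6. Catecholborane (CHCl3, 0 °C) followed by NaOAc·3H2O (reflux) would reduce it to the methylene compound 29 (Kabalka reduction) with the C8=C9 alkene left in place.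

Further compounds
F1 | step 18 | (2E)-3-{(4R,5S)-4-[(3E)-4-[2-(2,2-dimethyl-4,7-dihydro-1,3-dioxepin-5-yl)ethyl]-3-methyl-5-[(trimethylsilyl)methyl]hexa-3,5-dien-1-yl]-2,2,5-trimethyl-1,3-dioxan-5-yl}prop-2-enal | C=C(C[Si](C)(C)C)/C(CCC1=CCOC(C)(C)OC1)=C(/CC[C@H]2OC(C)(C)OC[C@]2(C)/C=C/C=O)C
F2 | step 18 | (3R,4S,5S,6R,10R)-6-formyl analogue of 28 (formyl in place of nitro) | C[Si](C)(C)CC1=C(CCC3=CCOC(C)(C)OC3)[C@]2(C)CC[C@H]4OC(C)(C)OC[C@]4(C)[C@H]2[C@H](C=O)C1
F3 | step 15 | N-methoxy-N-methyl amide corresponding to ester 22 | CON(C)C(=O)/C(CCC1=CCOC(C)(C)OC1)=C(/CC[C@H]2OC(C)(C)OC[C@]2(C)CO)C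
F4 | step 15 | (3E)-3-[2-(2,2-dimethyl-4,7-dihydro-1,3-dioxepin-5-yl)ethyl]-6-[(4R,5S)-5-(hydroxymethyl)-2,2,5-trimethyl-1,3-dioxan-4-yl]-4-methyl-1-(trimethylsilyl)hex-3-en-2-one | C[Si](C)(C)CC(=O)/C(CCC1=CCOC(C)(C)OC1)=C(/CC[C@H]2OC(C)(C)OC[C@]2(C)CO)C
F5 | step 19 | (3R,4S,5S,10R)-6-oxo analogue of 29 | C[Si](C)(C)CC1=C(CCC3=CCOC(C)(C)OC3)[C@]2(C)CC[C@H]4OC(C)(C)OC[C@]4(C)[C@H]2C(=O)C1
F6 | step 19 | p-toluenesulfonylhydrazone of F5 | C[Si](C)(C)CC1=C(CCC3=CCOC(C)(C)OC3)[C@]2(C)CC[C@H]4OC(C)(C)OC[C@]4(C)[C@H]2C(=NNS(=O)(=O)c5ccc(C)cc5)C1
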